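**Retrosynthetic overview**
- Last bond: the E-stilbene, by Horner–Wadsworth–Emmons coupling of a benzofuranylmethyl phosphonate with an aryl aldehyde, then global debenzylation.
- Both halves come from one 2,3-diarylbenzofuran ester (aryloxy-ketone cyclodehydration, then C2–H arylation); the benzofuran ring is formed first.
- For the western half the benzofuran is reduced to the trans-dihydrobenzofuran (rings A/B, C-b, C-c) and resolved as an oxazolidinone imide.
- Key C–C bond (C-a–C-d): intermolecular Michael addition of a 4-benzyloxybenzyl sulfonium ylide to an ortho-quinone methide, closing a second trans-dihydrobenzofuran.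
- That second ring is opened by Lewis acid and ring B closes the seven-membered ring (Friedel–Crafts); ring order: benzofuran, dihydrobenzofuran, second dihydrobenzofuran, cycloheptane.

**Labels.** Ring A = benzo ring of the first dihydrobenzofuran; ring B = its 3,5-dioxygenated 3-aryl group; ring L = the phenol ring that links the two halves. C-b/C-c = C3/C2 of that dihydrobenzofuran; C-a = CH joined to ring A and ring L; C-d = CH carrying the second 4-oxyphenyl group. Target: C-a R, C-b S, C-c S, C-d S. BF = 6-(benzyloxy)-2-[4-(benzyloxy)phenyl]-3-[3,5-bis(benzyloxy)phenyl]-1-benzofuran-4-yl. DHB = the (2S,3S)-2,3-dihydro analogue of BF. Cy = the tetracycle of 29 (dihydrobenzofuran fused to the cycloheptane, five OBn in all) attached through C-a.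

Assumption: the two C-a epimers formed in step 18 are separable by chromatography; the facial preference argued there is a conformational prediction, not a measured ratio.

**Step 1**
Reactants: 1 methyl 3,5-dihydroxybenzoate
Product: 2 methyl 3-(benzyloxy)-5-hydroxybenzoate
Conditions: BnBr (1.0 equiv), K2CO3, DMF, rt; chromatography, diol recycled
Reagents that add atoms: benzyl bromide, BrCc1ccccc1
Why: Williamson mono-O-benzylation of a symmetric diphenol is statistical but the mono-ether is easily separated from diol and bis-ether.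

**Step 2**
Reactants: 3 1-[3,5-bis(benzyloxy)phenyl]ethanone
Product: 4 2-bromo-1-[3,5-bis(benzyloxy)phenyl]ethanone
Conditions: CuBr2 (2 equiv), EtOAc–CHCl3, reflux
Reagents that add atoms: copper dibromide, Br[Cu]Br
Why: Copper-mediated α-bromination of the aryl methyl ketone through its enol avoids bromination of the electron-rich ring.

**Step 3**
Reactants: 2 methyl 3-(benzyloxy)-5-hydroxybenzoate; 4 2-bromo-1-[3,5-bis(benzyloxy)phenyl]ethanone
Product: 5 methyl 3-(benzyloxy)-5-{2-[3,5-bis(benzyloxy)phenyl]-2-oxoethoxy}benzoate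
Conditions: K2CO3, acetone, reflux
Reagents that add atoms: none
Why: Williamson ether synthesis, SN2 of the phenoxide on a reactive α-bromoketone.

**Step 4**
Reactants: 5 methyl 3-(benzyloxy)-5-{2-[3,5-bis(benzyloxy)phenyl]-2-oxoethoxy}benzoate
Product: 6 methyl 6-(benzyloxy)-3-[3,5-bis(benzyloxy)phenyl]-1-benzofuran-4-carboxylate
Conditions: Bi(OTf)3 (10 mol %), CH2Cl2, reflux
Reagents that add atoms: none
Why: Lewis-acid cyclodehydration (intramolecular Friedel–Crafts hydroxyalkylation, then loss of water) at the ring carbon ortho to the ether oxygen and para to OBn gives the 3-aryl-4-carboxylate benzofuran.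

**Step 5**
Reactants: 6 methyl 6-(benzyloxy)-3-[3,5-bis(benzyloxy)phenyl]-1-benzofuran-4-carboxylate; 7 1-(benzyloxy)-4-bromobenzene
Product: 8 BF-CO2Me (methyl 6-(benzyloxy)-2-[4-(benzyloxy)phenyl]-3-[3,5-bis(benzyloxy)phenyl]-1-benzofuran-4-carboxylate)
Conditions: Pd(OAc)2 (5 mol %), PCy3·HBF4 (10 mol %), PivOH (30 mol %), K2CO3, DMA, 110 °C
Reagents that add atoms: none
Why: Palladium-catalysed direct C2–H arylation of the benzofuran by concerted metalation–deprotonation; C2 is the only furan C–H.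

**Step 6**
Reactants: 8 BF-CO2Me
Product: 9 BF-CH2OH
Conditions: i-Bu2AlH, CH2Cl2, −78 to 0 °C; aq. potassium sodium tartrate
Reagents that add atoms: none
Why: Hydride reduction of the aryl ester to the benzylic alcohol; benzyl ethers and the benzofuran are inert.

**Step 7**
Reactants: 9 BF-CH2OH
Product: 10 BF-CH2Br
Conditions: CBr4, PPh3, CH2Cl2, 0 °C
Reagents that add atoms: carbon tetrabromide, BrC(Br)(Br)Br
Why: Appel bromination converts the benzylic alcohol under neutral conditions.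

**Step 8**
Reactants: 10 BF-CH2Br
Product: 11 BF-CH2P(O)(OEt)2
Conditions: P(OEt)3 (neat), 130 °C
Reagents that add atoms: triethyl phosphite, CCOP(OCC)OCC
Why: Michaelis–Arbuzov reaction of a benzylic bromide.

**Step 9**
Reactants: 8 BF-CO2Me
Product: 12 racemic trans-dihydrobenzofuran methyl ester (rac-DHB-CO2Me)
Conditions: Et3SiH (5 equiv), CF3CO2H–CH2Cl2 (1:1), 0 °C to rt
Reagents that add atoms: none
Why: Ionic hydrogenation: C3 protonation gives an oxocarbenium ion stabilised by the 2-aryl group, and hydride from Et3SiH enters C2; the 2,3-trans ring forms (racemic).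

**Step 10**
Reactants: 12 rac-DHB-CO2Me
Product: 13 racemic trans acid (rac-DHB-CO2H)
Conditions: LiOH, THF–MeOH–H2O, 50 °C; then 1 M HCl
Reagents that add atoms: lithium hydroxide, [Li+].[OH-]
Why: Saponification of the hindered methyl ester; no stereocentre is acidic enough to epimerise.

**Step 11**
Reactants: 13 rac-DHB-CO2H; 14 (S)-4-benzyl-1,3-oxazolidin-2-one
Product: 16 (S)-4-benzyl-3-(DHB-carbonyl)-1,3-oxazolidin-2-one, via acid chloride 15 (not isolated)
Conditions: (COCl)2, DMF (cat.), CH2Cl2, 0 °C to rt; then 14, n-BuLi, THF, −78 to 0 °C; silica separation of the two diastereomers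
Reagents that add atoms: none
Why: N-Acylation of the lithiated Evans oxazolidinone turns the racemate into two diastereomeric imides that are separated by chromatography (resolution, no new stereocentre; the (2S,3S) isomer is assigned by X-ray against the auxiliary).

**Step 12**
Reactants: 16 (S)-4-benzyl-3-(DHB-carbonyl)-1,3-oxazolidin-2-one
Product: 17 DHB-CH2OH
Conditions: LiBH4, THF–MeOH, 0 °C to rt
Reagents that add atoms: none
Why: Reductive cleavage of the N-acyl oxazolidinone at the exocyclic carbonyl gives the primary alcohol and returns the auxiliary.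

**Step 13**
Reactants: 17 DHB-CH2OH
Product: 18 DHB-CHO
Conditions: Dess–Martin periodinane, NaHCO3, CH2Cl2, rt
Reagents that add atoms: none
Why: Dess–Martin oxidation of a benzylic alcohol stops at the aldehyde and leaves the two ring stereocentres untouched.

**Step 14**
Reactants: 19 methyl 4-hydroxy-3-iodobenzoate
Product: 20 methyl 3-iodo-4-[(triisopropylsilyl)oxy]benzoate
Conditions: TIPSCl, imidazole, DMF, rt
Reagents that add atoms: triisopropylsilyl chloride, CC(C)[Si](Cl)(C(C)C)C(C)C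
Why: Standard silylation; the bulky silyl group resists migration in the next step and is removed by fluoride later.

**Step 15**
Reactants: 20 methyl 3-iodo-4-[(triisopropylsilyl)oxy]benzoate; 18 DHB-CHO
Product: 22 methyl 3-[DHB-CH(OH)]-4-[(triisopropylsilyl)oxy]benzoate (carbinol epimers), via arylmagnesium chloride 21 (not isolated)
Conditions: i-PrMgCl·LiCl, THF, −40 °C; then 18, −40 to −10 °C; aq. NH4Cl
Reagents that add atoms: none
Why: Iodine–magnesium exchange tolerates the ester at −40 °C and the aryl Grignard adds 1,2 to the aldehyde; the new carbinol centre forms as a mixture that is erased in step 18.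

**Step 16**
Reactants: 22 methyl 3-[DHB-CH(OH)]-4-[(triisopropylsilyl)oxy]benzoate
Product: 23 methyl 3-[DHB-CH(OAc)]-4-[(triisopropylsilyl)oxy]benzoate
Conditions: Ac2O, Et3N, DMAP (cat.), CH2Cl2, 0 °C
Reagents that add atoms: acetic anhydride, CC(=O)OC(C)=O
Why: DMAP-catalysed acetylation installs the leaving group for base-free quinone methide generation; acid is avoided because a C-a cation would be trapped by ring B in a six-membered ring.

**Step 17**
Reactants: 24 [4-(benzyloxy)phenyl]methanol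
Product: 25 1-[4-(benzyloxy)benzyl]tetrahydrothiophenium tetrafluoroborate
Conditions: tetrahydrothiophene, HBF4·OEt2, CH2Cl2, 0 °C to rt
Reagents that add atoms: tetrahydrothiophene, C1CCSC1; tetrafluoroboric acid, [H+].F[B-](F)(F)F
Why: Acid-promoted S-alkylation through the 4-benzyloxybenzyl cation gives a sulfonium salt with a non-nucleophilic counter-ion.

**Step 18 (key step)**
Reactants: 23 methyl 3-[DHB-CH(OAc)]-4-[(triisopropylsilyl)oxy]benzoate; 25 1-[4-(benzyloxy)benzyl]tetrahydrothiophenium tetrafluoroborate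
Product: 28 methyl (2R,3R)-2-[4-(benzyloxy)phenyl]-3-DHB-2,3-dihydro-1-benzofuran-5-carboxylate, via sulfonium ylide 26 (not isolated), via ortho-quinone methide 27 (not isolated)
Conditions: 25 (2 equiv), KOt-Bu (2 equiv), THF, −78 °C; then 23, Bu4NF (1.1 equiv), −78 to 0 °C; chromatography
Reagents that add atoms: none
Why: Fluoride-triggered 1,4-elimination of acetate gives 27, ylide 26 adds to its exocyclic carbon in an intermolecular Michael reaction (forming C-a–C-d) and the ring oxygen then displaces tetrahydrothiophene (Michael-initiated ring closure) to the 2,3-trans ring; C-a is set by attack on the outer face of 27 in the conformer that holds the quinoid ring anti to ring B, and the minor (2S,3S) trans isomer is removed by chromatography.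

**Step 19**
Reactants: 28 methyl (2R,3R)-2-[4-(benzyloxy)phenyl]-3-DHB-2,3-dihydro-1-benzofuran-5-carboxylate
Product: 29 methyl 4-hydroxy-3-Cy-benzoate (C-a R, C-b S, C-c S, C-d S)
Conditions: BF3·OEt2 (0.5 equiv), CH2Cl2, −40 to 0 °C
Reagents that add atoms: none
Why: The Lewis acid heterolyses the benzylic C2–O bond of the ester-bearing ring (better phenol leaving group) and ring B attacks the 4-benzyloxybenzyl cationic carbon in a seven-membered Friedel–Crafts alkylation, the aryl group at C-d ending trans and pseudo-equatorial to ring L while C-a is untouched.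

**Step 20**
Reactants: 29 methyl 4-hydroxy-3-Cy-benzoate
Product: 30 methyl 4-(benzyloxy)-3-Cy-benzoate
Conditions: BnBr, K2CO3, DMF, 40 °C
Reagents that add atoms: benzyl bromide, BrCc1ccccc1
Why: Williamson O-benzylation of the acidic para-ester phenol, so that the later olefination is not slowed by a phenoxide.

**Step 21**
Reactants: 30 methyl 4-(benzyloxy)-3-Cy-benzoate
Product: 31 [4-(benzyloxy)-3-Cy-phenyl]methanol
Conditions: i-Bu2AlH, CH2Cl2, −78 to 0 °C; aq. potassium sodium tartrate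
Reagents that add atoms: none
Why: Hydride reduction of the ester to the benzylic alcohol.

**Step 22**
Reactants: 31 [4-(benzyloxy)-3-Cy-phenyl]methanol
Product: 32 4-(benzyloxy)-3-Cy-benzaldehyde
Conditions: Dess–Martin periodinane, NaHCO3, CH2Cl2, rt
Reagents that add atoms: none
Why: Dess–Martin oxidation to the aldehyde under buffered, non-epimerising conditions.

**Step 23**
Reactants: 32 4-(benzyloxy)-3-Cy-benzaldehyde; 11 BF-CH2P(O)(OEt)2
Product: 33 deca-O-benzyl ether of the target ((E)-stilbene)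
Conditions: 11, KOt-Bu (1.0 equiv), THF, 0 °C; then 32, 0 °C to rt
Reagents that add atoms: none
Why: Horner–Wadsworth–Emmons olefination of a benzylic phosphonate anion with an aryl aldehyde gives the E-stilbene; the base is consumed before the dihydrobenzofuran is added.

**Step 24**
Reactants: 33 deca-O-benzyl ether of the target
Product: 34 CNP0339094.1 (target)
Conditions: BCl3 (30 equiv), pentamethylbenzene (40 equiv), CH2Cl2, −78 to −40 °C; MeOH quench
Reagents that add atoms: none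
Why: Lewis-acid cleavage of aryl benzyl ethers with pentamethylbenzene as a non-basic benzyl-cation scavenger spares the stilbene, the benzofuran and the four stereocentres.

**Compound list**
1 | methyl 3,5-dihydroxybenzoate | COC(=O)c1cc(O)cc(O)c1 | starting material
2 | methyl 3-(benzyloxy)-5-hydroxybenzoate | COC(=O)c1cc(O)cc(OCc2ccccc2)c1 | intermediate
3 | 1-[3,5-bis(benzyloxy)phenyl]ethanone | CC(=O)c1cc(OCc2ccccc2)cc(OCc2ccccc2)c1 | starting material
4 | 2-bromo-1-[3,5-bis(benzyloxy)phenyl]ethanone | BrCC(=O)c1cc(OCc2ccccc2)cc(OCc2ccccc2)c1 | intermediate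
5 | methyl 3-(benzyloxy)-5-{2-[3,5-bis(benzyloxy)phenyl]-2-oxoethoxy}benzoate | COC(=O)c1cc(OCC(=O)c2cc(OCc3ccccc3)cc(OCc3ccccc3)c2)cc(OCc2ccccc2)c1 | intermediate
6 | methyl 6-(benzyloxy)-3-[3,5-bis(benzyloxy)phenyl]-1-benzofuran-4-carboxylate | COC(=O)c1cc(OCc2ccccc2)cc2occ(-c3cc(OCc4ccccc4)cc(OCc4ccccc4)c3)c12 | intermediate
7 | 1-(benzyloxy)-4-bromobenzene | Brc1ccc(OCc2ccccc2)cc1 | starting material
8 | methyl 6-(benzyloxy)-2-[4-(benzyloxy)phenyl]-3-[3,5-bis(benzyloxy)phenyl]-1-benzofuran-4-carboxylate (BF-CO2Me) | COC(=O)c1cc(OCc2ccccc2)cc2oc(-c3ccc(OCc4ccccc4)cc3)c(-c3cc(OCc4ccccc4)cc(OCc4ccccc4)c3)c12 | intermediate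
9 | {6-(benzyloxy)-2-[4-(benzyloxy)phenyl]-3-[3,5-bis(benzyloxy)phenyl]-1-benzofuran-4-yl}methanol | OCc1cc(OCc2ccccc2)cc2oc(-c3ccc(OCc4ccccc4)cc3)c(-c3cc(OCc4ccccc4)cc(OCc4ccccc4)c3)c12 | intermediate
10 | 6-(benzyloxy)-2-[4-(benzyloxy)phenyl]-3-[3,5-bis(benzyloxy)phenyl]-4-(bromomethyl)-1-benzofuran | BrCc1cc(OCc2ccccc2)cc2oc(-c3ccc(OCc4ccccc4)cc3)c(-c3cc(OCc4ccccc4)cc(OCc4ccccc4)c3)c12 | intermediate
11 | diethyl ({6-(benzyloxy)-2-[4-(benzyloxy)phenyl]-3-[3,5-bis(benzyloxy)phenyl]-1-benzofuran-4-yl}methyl)phosphonate | CCOP(=O)(OCC)Cc1cc(OCc2ccccc2)cc2oc(-c3ccc(OCc4ccccc4)cc3)c(-c3cc(OCc4ccccc4)cc(OCc4ccccc4)c3)c12 | intermediate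
12 | methyl rac-(2S,3S)-6-(benzyloxy)-2-[4-(benzyloxy)phenyl]-3-[3,5-bis(benzyloxy)phenyl]-2,3-dihydro-1-benzofuran-4-carboxylate (trans, racemic; one enantiomer drawn) | COC(=O)c1cc(OCc2ccccc2)cc2c1[C@H](c1cc(OCc3ccccc3)cc(OCc3ccccc3)c1)[C@@H](c1ccc(OCc3ccccc3)cc1)O2 | intermediate
13 | rac-(2S,3S)-6-(benzyloxy)-2-[4-(benzyloxy)phenyl]-3-[3,5-bis(benzyloxy)phenyl]-2,3-dihydro-1-benzofuran-4-carboxylic acid (trans, racemic; one enantiomer drawn) | OC(=O)c1cc(OCc2ccccc2)cc2c1[C@H](c1cc(OCc3ccccc3)cc(OCc3ccccc3)c1)[C@@H](c1ccc(OCc3ccccc3)cc1)O2 | intermediate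
14 | (S)-4-benzyl-1,3-oxazolidin-2-one | O=C1OC[C@H](Cc2ccccc2)N1 | starting material
15 | acid chloride of 13 (trans, racemic; one enantiomer drawn) | ClC(=O)c1cc(OCc2ccccc2)cc2c1[C@H](c1cc(OCc3ccccc3)cc(OCc3ccccc3)c1)[C@@H](c1ccc(OCc3ccccc3)cc1)O2 | intermediate
16 | (4S)-4-benzyl-3-{[(2S,3S)-6-(benzyloxy)-2-[4-(benzyloxy)phenyl]-3-[3,5-bis(benzyloxy)phenyl]-2,3-dihydro-1-benzofuran-4-yl]carbonyl}-1,3-oxazolidin-2-one | O=C1OC[C@H](Cc2ccccc2)N1C(=O)c1cc(OCc2ccccc2)cc2c1[C@H](c1cc(OCc3ccccc3)cc(OCc3ccccc3)c1)[C@@H](c1ccc(OCc3ccccc3)cc1)O2 | intermediate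
17 | [(2S,3S)-6-(benzyloxy)-2-[4-(benzyloxy)phenyl]-3-[3,5-bis(benzyloxy)phenyl]-2,3-dihydro-1-benzofuran-4-yl]methanol (DHB-CH2OH) | OCc1cc(OCc2ccccc2)cc2c1[C@H](c1cc(OCc3ccccc3)cc(OCc3ccccc3)c1)[C@@H](c1ccc(OCc3ccccc3)cc1)O2 | intermediate
18 | (2S,3S)-6-(benzyloxy)-2-[4-(benzyloxy)phenyl]-3-[3,5-bis(benzyloxy)phenyl]-2,3-dihydro-1-benzofuran-4-carbaldehyde (DHB-CHO) | O=Cc1cc(OCc2ccccc2)cc2c1[C@H](c1cc(OCc3ccccc3)cc(OCc3ccccc3)c1)[C@@H](c1ccc(OCc3ccccc3)cc1)O2 | intermediate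
19 | methyl 4-hydroxy-3-iodobenzoate | COC(=O)c1ccc(O)c(I)c1 | starting material
20 | methyl 3-iodo-4-[(triisopropylsilyl)oxy]benzoate | COC(=O)c1ccc(O[Si](C(C)C)(C(C)C)C(C)C)c(I)c1 | intermediate
21 | [5-(methoxycarbonyl)-2-(triisopropylsilyloxy)phenyl]magnesium chloride | COC(=O)c1ccc(O[Si](C(C)C)(C(C)C)C(C)C)c([Mg]Cl)c1 | intermediate
22 | methyl 3-{hydroxy[(2S,3S)-DHB]methyl}-4-[(triisopropylsilyl)oxy]benzoate (both carbinol epimers) | COC(=O)c1ccc(O[Si](C(C)C)(C(C)C)C(C)C)c(c1)C(O)c1cc(OCc2ccccc2)cc2c1[C@H](c1cc(OCc3ccccc3)cc(OCc3ccccc3)c1)[C@@H](c1ccc(OCc3ccccc3)cc1)O2 | intermediate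
23 | methyl 3-{acetoxy[(2S,3S)-DHB]methyl}-4-[(triisopropylsilyl)oxy]benzoate (both epimers) | COC(=O)c1ccc(O[Si](C(C)C)(C(C)C)C(C)C)c(c1)C(OC(C)=O)c1cc(OCc2ccccc2)cc2c1[C@H](c1cc(OCc3ccccc3)cc(OCc3ccccc3)c1)[C@@H](c1ccc(OCc3ccccc3)cc1)O2 | intermediate
24 | [4-(benzyloxy)phenyl]methanol | OCc1ccc(OCc2ccccc2)cc1 | starting material
25 | 1-[4-(benzyloxy)benzyl]tetrahydrothiophenium tetrafluoroborate | c1ccc(COc2ccc(C[S+]3CCCC3)cc2)cc1.F[B-](F)(F)F | intermediate
26 | [4-(benzyloxy)phenyl](tetrahydrothiophenium-1-yl)methanide (sulfonium ylide) | [CH-](c1ccc(OCc2ccccc2)cc1)[S+]1CCCC1 | intermediate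
27 | methyl 3-{[(2S,3S)-DHB]methylidene}-4-oxocyclohexa-1,5-diene-1-carboxylate (ortho-quinone methide) | COC(=O)C1=CC(=Cc2cc(OCc3ccccc3)cc3c2[C@H](c2cc(OCc4ccccc4)cc(OCc4ccccc4)c2)[C@@H](c2ccc(OCc4ccccc4)cc2)O3)C(=O)C=C1 | intermediate
28 | methyl (2R,3R)-2-[4-(benzyloxy)phenyl]-3-[(2S,3S)-DHB]-2,3-dihydro-1-benzofuran-5-carboxylate (both rings trans) | COC(=O)c1ccc2c(c1)[C@@H](c1cc(OCc3ccccc3)cc3c1[C@H](c1cc(OCc4ccccc4)cc(OCc4ccccc4)c1)[C@@H](c1ccc(OCc4ccccc4)cc1)O3)[C@H](c1ccc(OCc3ccccc3)cc1)O2 | intermediate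
29 | methyl 4-hydroxy-3-Cy-benzoate: C-a (R) joins ring L, ring A and C-d; C-d (S) carries 4-(benzyloxy)phenyl and is bonded to ring B; C-b (S), C-c (S) trans-dihydrobenzofuran | COC(=O)c1ccc(O)c([C@H]2c3cc(OCc4ccccc4)cc5c3[C@H](c3cc(OCc4ccccc4)cc(OCc4ccccc4)c3[C@@H]2c2ccc(OCc4ccccc4)cc2)[C@@H](c2ccc(OCc4ccccc4)cc2)O5)c1 | intermediate
30 | methyl 4-(benzyloxy)-3-Cy-benzoate (same four stereocentres) | COC(=O)c1ccc(OCc4ccccc4)c([C@H]2c3cc(OCc4ccccc4)cc5c3[C@H](c3cc(OCc4ccccc4)cc(OCc4ccccc4)c3[C@@H]2c2ccc(OCc4ccccc4)cc2)[C@@H](c2ccc(OCc4ccccc4)cc2)O5)c1 | intermediate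
31 | [4-(benzyloxy)-3-Cy-phenyl]methanol | OCc1ccc(OCc4ccccc4)c([C@H]2c3cc(OCc4ccccc4)cc5c3[C@H](c3cc(OCc4ccccc4)cc(OCc4ccccc4)c3[C@@H]2c2ccc(OCc4ccccc4)cc2)[C@@H](c2ccc(OCc4ccccc4)cc2)O5)c1 | intermediate
32 | 4-(benzyloxy)-3-Cy-benzaldehyde | O=Cc1ccc(OCc4ccccc4)c([C@H]2c3cc(OCc4ccccc4)cc5c3[C@H](c3cc(OCc4ccccc4)cc(OCc4ccccc4)c3[C@@H]2c2ccc(OCc4ccccc4)cc2)[C@@H](c2ccc(OCc4ccccc4)cc2)O5)c1 | intermediate
33 | deca-O-benzyl ether of the target, (E)-stilbene joining BF (C4) to ring L of 32 | c8ccccc8COc1ccc(-c2oc3cc(OCc8ccccc8)cc(/C=C/c4ccc(OCc8ccccc8)c([C@H]5c6cc(OCc8ccccc8)cc7c6[C@H](c6cc(OCc8ccccc8)cc(OCc8ccccc8)c6[C@@H]5c5ccc(OCc8ccccc8)cc5)[C@@H](c5ccc(OCc8ccccc8)cc5)O7)c4)c3c2-c2cc(OCc8ccccc8)cc(OCc8ccccc8)c2)cc1 | intermediate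
34 | CNP0339094.1 (C-a R, C-b S, C-c S, C-d S; E-alkene) | Oc1ccc(-c2oc3cc(O)cc(/C=C/c4ccc(O)c([C@H]5c6cc(O)cc7c6[C@H](c6cc(O)cc(O)c6[C@@H]5c5ccc(O)cc5)[C@@H](c5ccc(O)cc5)O7)c4)c3c2-c2cc(O)cc(O)c2)cc1 | target

**Totals**
Total step count: 24. Longest linear sequence: 18 steps (1, 3, 4, 5, 9–13, 15, 16, 18–24).

**Three steps most likely to fail, with fallbacks**

Step 9 (ionic hydrogenation). The ester-deactivated, crowded benzofuran may reduce slowly, and long exposure to CF3CO2H can cleave or migrate benzyl groups. Fallback, setting out from 8 and returning at 12: hydrogenate 8 over Pd(OH)2/C (H2 50 bar, EtOAc–AcOH, 60 °C), which saturates the furan from one face and removes the four benzyl groups, giving the racemic cis-dihydrobenzofuran tetraphenol ester F1. Catalytic CF3CO2H in MeCN at rt then equilibrates C2 through reversible C2–O heterolysis to the racemic trans tetraphenol ester F2. BnBr (4.4 equiv) and K2CO3 in DMF re-benzylate the four phenols and give 12.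

Step 18 (Michael addition and ring closure). The facial preference at C-a rests only on a conformational bias and may be low, and the quinone methide can dimerise. Fallback with reagent control, setting out from 22 and returning at 29: Dess–Martin oxidation of 22 gives the diaryl ketone F3, and Bu4NF gives the phenol ketone F4. 4-(Benzyloxy)benzyl chloride and K2CO3 in DMF give the aryl benzyl ether ketone F5, and TsNHNH2 in EtOH at 70 °C gives the tosylhydrazone F6. NaH and gentle warming with Rh2(PTAD)4 (a dirhodium tetracarboxylate of divalent rhodium; the catalyst antipode that gives 3R is used) release the diazo compound F7, whose carbene inserts into the neighbouring O–CH2 bond (1,5 C–H insertion) to give the cis-dihydrobenzofuran F8 with C-a fixed by the catalyst. F8 is treated as in step 19; C2 is ionised there, so cis or trans does not matter, and 29 results.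

Step 19 (ring opening and seven-ring Friedel–Crafts closure). The cation may instead lose the C-a proton to a triarylethene, or the other dihydrobenzofuran may open. Fallback through a neutral para-quinone methide, setting out from 23 and returning at 30: [4-(allyloxy)phenyl]methanol, tetrahydrothiophene and HBF4·OEt2 give the allyloxy sulfonium salt F9. KOt-Bu converts it into the allyloxy ylide F10, which reacts with 23 and Bu4NF as in step 18 to give the O-allyl annulation product F11. Pd(PPh3)4 (zerovalent palladium) and morpholine in THF free the para-phenol F12. Warming F12 in 1,1,1,3,3,3-hexafluoropropan-2-ol opens the ring to the para-quinone methide F13, which ring B captures to give the seven-ring bis-phenol F14. BnBr (2.2 equiv) and K2CO3 in DMF then give 30.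

**Further compounds**
F1 | step 9 | methyl rac-(2R,3S)-6-hydroxy-2-(4-hydroxyphenyl)-3-(3,5-dihydroxyphenyl)-2,3-dihydro-1-benzofuran-4-carboxylate (cis, racemic; one enantiomer drawn) | COC(=O)c1cc(O)cc2c1[C@H](c1cc(O)cc(O)c1)[C@H](c1ccc(O)cc1)O2
F2 | step 9 | methyl rac-(2S,3S)-6-hydroxy-2-(4-hydroxyphenyl)-3-(3,5-dihydroxyphenyl)-2,3-dihydro-1-benzofuran-4-carboxylate (trans, racemic; one enantiomer drawn) | COC(=O)c1cc(O)cc2c1[C@H](c1cc(O)cc(O)c1)[C@@H](c1ccc(O)cc1)O2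
F3 | step 18 | methyl 3-[(2S,3S)-DHB-carbonyl]-4-[(triisopropylsilyl)oxy]benzoate | COC(=O)c1ccc(O[Si](C(C)C)(C(C)C)C(C)C)c(c1)C(=O)c1cc(OCc2ccccc2)cc2c1[C@H](c1cc(OCc3ccccc3)cc(OCc3ccccc3)c1)[C@@H](c1ccc(OCc3ccccc3)cc1)O2
F4 | step 18 | methyl 3-[(2S,3S)-DHB-carbonyl]-4-hydroxybenzoate | COC(=O)c1ccc(O)c(c1)C(=O)c1cc(OCc2ccccc2)cc2c1[C@H](c1cc(OCc3ccccc3)cc(OCc3ccccc3)c1)[C@@H](c1ccc(OCc3ccccc3)cc1)O2
F5 | step 18 | methyl 4-{[4-(benzyloxy)benzyl]oxy}-3-[(2S,3S)-DHB-carbonyl]benzoate | COC(=O)c1ccc(OCc2ccc(OCc3ccccc3)cc2)c(c1)C(=O)c1cc(OCc2ccccc2)cc2c1[C@H](c1cc(OCc3ccccc3)cc(OCc3ccccc3)c1)[C@@H](c1ccc(OCc3ccccc3)cc1)O2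
F6 | step 18 | tosylhydrazone of F5 | COC(=O)c1ccc(OCc2ccc(OCc3ccccc3)cc2)c(c1)C(=NNS(=O)(=O)c1ccc(C)cc1)c1cc(OCc2ccccc2)cc2c1[C@H](c1cc(OCc3ccccc3)cc(OCc3ccccc3)c1)[C@@H](c1ccc(OCc3ccccc3)cc1)O2
F7 | step 18 | diazo compound from F6 | COC(=O)c1ccc(OCc2ccc(OCc3ccccc3)cc2)c(c1)C(=[N+]=[N-])c1cc(OCc2ccccc2)cc2c1[C@H](c1cc(OCc3ccccc3)cc(OCc3ccccc3)c1)[C@@H](c1ccc(OCc3ccccc3)cc1)O2
F8 | step 18 | methyl (2S,3R)-2-[4-(benzyloxy)phenyl]-3-[(2S,3S)-DHB]-2,3-dihydro-1-benzofuran-5-carboxylate (new ring cis) | COC(=O)c1ccc2c(c1)[C@@H](c1cc(OCc3ccccc3)cc3c1[C@H](c1cc(OCc4ccccc4)cc(OCc4ccccc4)c1)[C@@H](c1ccc(OCc4ccccc4)cc1)O3)[C@@H](c1ccc(OCc3ccccc3)cc1)O2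
F9 | step 19 | 1-[4-(allyloxy)benzyl]tetrahydrothiophenium tetrafluoroborate | C=CCOc1ccc(C[S+]2CCCC2)cc1.F[B-](F)(F)F
F10 | step 19 | [4-(allyloxy)phenyl](tetrahydrothiophenium-1-yl)methanide | C=CCOc1ccc([CH-][S+]2CCCC2)cc1
F11 | step 19 | methyl (2R,3R)-2-[4-(allyloxy)phenyl]-3-[(2S,3S)-DHB]-2,3-dihydro-1-benzofuran-5-carboxylate | COC(=O)c1ccc2c(c1)[C@@H](c1cc(OCc3ccccc3)cc3c1[C@H](c1cc(OCc4ccccc4)cc(OCc4ccccc4)c1)[C@@H](c1ccc(OCc4ccccc4)cc1)O3)[C@H](c1ccc(OCC=C)cc1)O2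
F12 | step 19 | methyl (2R,3R)-2-(4-hydroxyphenyl)-3-[(2S,3S)-DHB]-2,3-dihydro-1-benzofuran-5-carboxylate | COC(=O)c1ccc2c(c1)[C@@H](c1cc(OCc3ccccc3)cc3c1[C@H](c1cc(OCc4ccccc4)cc(OCc4ccccc4)c1)[C@@H](c1ccc(OCc4ccccc4)cc1)O3)[C@H](c1ccc(O)cc1)O2
F13 | step 19 | methyl 4-hydroxy-3-{1-[(2S,3S)-DHB]-2-(4-oxocyclohexa-2,5-dien-1-ylidene)ethyl}benzoate (para-quinone methide, C-a retained) | COC(=O)c1ccc(O)c(c1)[C@@H](c1cc(OCc3ccccc3)cc3c1[C@H](c1cc(OCc4ccccc4)cc(OCc4ccccc4)c1)[C@@H](c1ccc(OCc4ccccc4)cc1)O3)C=C1C=CC(=O)C=C1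
F14 | step 19 | analogue of 29 with a free 4-hydroxyphenyl group at C-d (C-a R, C-b S, C-c S, C-d S) | COC(=O)c1ccc(O)c([C@H]2c3cc(OCc4ccccc4)cc5c3[C@H](c3cc(OCc4ccccc4)cc(OCc4ccccc4)c3[C@@H]2c2ccc(O)cc2)[C@@H](c2ccc(OCc4ccccc4)cc2)O5)c1
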